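Readings and results are simulated with made-up constants.

Hours are what this flask is given: 6.0 h, which is 9.00 times the 40.0 min of Tuesday's run, on the same recipe at half the concentration.

in all of them: free catalyst 0.5 mol%

| flask | starting material | coupling partner | second substrate | remark | time |
|---|---|---|---|---|---|
| Tuesday's | 0.20 M | 1.8 equiv | 1 equiv | run made earlier |  |
| flask | 0.10 M | 1.80 equiv | 1.00 equiv |  | 6.0 h |

Tuesday's run (percent of the starting material charged)

| time / min | starting material / % | target / % |
|---|---|---|
| 2.50 | 90.7 | 5.2 |
| 8.00 | 76.0 | 13.2 |
| 12.0 | 68.5 | 18.0 |
| 20.0 | 56.6 | 22.8 |
| 30.0 | 47.1 | 27.2 |
| 40.0 | 39.6 | 29.9 |

(scatter of a reading: 0.3 percentage points)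

* the state of affairs at 6.0 h: stopped, and by what, or still going (the coupling partner has run out first / it is still moving / all of the starting material has reacted)
* part of the starting material gone at 6.0 h
* the target standing at 6.0 h, as a percentage of the starting material charged
* the uncatalysed product standing at 6.0 h, as a percentage of the starting material charged

- no earlier run changes the charge of free catalyst; that part of a forecast is a guess
- the reaction counts as stopped when no species that holds the starting material changes by six tenths of a point or more over the second half of the time

Tuesday's target is still rising at 29.9% at its last reading, and yet I expect this flask, with all those extra hours, to end below that.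

From Tuesday's run I read the catalysed pseudo-first-order constant as the target's gain per minute over the starting material standing. It reads 0.0175 min⁻¹ between the first two readings and 0.00623 min⁻¹ between the last two. I assume the rate is first order in starting material, coupling partner and free catalyst, and that one partner goes with each starting material consumed. Part of the fall is then partner used, and I put the remainder down to free catalyst decaying. The time in which free catalyst falls by a factor of e reads as 39.7 min, and this catalyst life is what I carry.

In this flask the concentrations of catalyst and partner halve, so the starting constant drops to a quarter of Tuesday's, to 0.00549 min⁻¹. Since the life is far shorter than the time, the late hours add little target. Constant times life gives 21.8% of target with starting material and partner held at charge, less than Tuesday's last reading. Both fall, so I expect the target below even that.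

The forecast says it is still moving, with 82% gone, 18% target and 64% uncatalysed product, on the ground: “This looks like catalyst dying”.

The flask gives: it is still moving, with 86.3% gone, 14.4% target and 71.9% uncatalysed product, which stands 7.9 percentage points above the forecast.

    second substrate + coupling partner + free catalyst → free catalyst + second product (k = 36.1 M⁻² min⁻¹)
    starting material + coupling partner → uncatalysed product (k = 0.0467 M⁻¹ min⁻¹)
    free catalyst → spent catalyst (k = 0.0235 min⁻¹)
    starting material + coupling partner + free catalyst → free catalyst + target (k = 64.3 M⁻² min⁻¹)

In this flask a life of 39.7 min puts free catalyst at 40.4% at 0.600 h, where it stands at 42.9%. The neighbouring flask, the same charge read at 1.5 h, is 2.27 lives in, so the same reckoning gives 10.4% free catalyst. It holds 12.1%, and its target already stands at 13.7%, beside 39.7% of uncatalysed product.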